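## Retrosynthetic overview

1. Macrolactone (18-membered, formed last): C2=C3 by ring-closing metathesis of a C17 acrylate with the C3 vinyl group left by a syn-crotylboration of a C5 enal.
2. Bromotetrahydrofuran (formed second): 5-endo bromoetherification of a C16,C17-diol onto the (E)-C18=C19 alkene; C17–C18 by Nozaki–Hiyama–Kishi coupling with a vinyl iodide carrying C18–C25.
3. Key C15–C16 bond: lithiated allyl MOM ether (an α-oxygenated allyl carbanion, a donor at a carbon that is normally an acceptor) as its chiral borane, added to (S)-citronellal; this sets C15 and C16 together.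
4. Oxazole (formed first): Hantzsch condensation of the citronellal-derived C10 amide with 1-bromobutane-2,3-dione; the acetyl group later becomes C7/C6/C5.
5. Side chain: C24 from (R)-lactic acid (Seebach alkylation), C21=C22 by Z-selective cross-metathesis.

Assumption: the SMILES is read as drawn, i.e. (2E,4S,5R,6E,13S,15S,16R,17R,18S,19R,21Z,24S) with labels C1 (lactone C=O) to C25 (CO2H); C8, C9 and C10 are oxazole C4, C5 and C2. These labels are used in the names below.

## Route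

Step 1
Reactants: 1 prop-2-en-1-ol (allyl alcohol)
Product: 2 3-(methoxymethoxy)prop-1-ene
Conditions: MOMCl, iPr2NEt, CH2Cl2, 0 °C → rt
Reagents that add atoms: chloromethyl methyl ether, COCCl
Why: Williamson-type O-alkylation of the alcohol by the oxocarbenium-like electrophile; no stereocentre is involved.

Step 2
Reactants: 2 3-(methoxymethoxy)prop-1-ene; 3 (S)-citronellal
Product: 6 (3S,4S,6S)-3-(methoxymethoxy)-6,10-dimethylundeca-1,9-dien-4-ol, via alkoxyallylborane 4 (not isolated), via borinate ester 5 (not isolated)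
Conditions: 2, sBuLi, THF, −78 °C; (+)-Ipc2BOMe [from (−)-α-pinene]; BF3·OEt2; 3, −78 °C; then NaOH, H2O2
Reagents that add atoms: none
Why: Brown γ-alkoxyallylboration: deprotonation of 2 gives an α-oxygenated allyl anion (reversed polarity at the future C16), held on boron as the (Z)-γ-alkoxyallylborane 4, which adds to the aldehyde through a closed chair transition state, so the Z geometry gives the 15,16-syn relationship and the isopinocampheyl groups direct attack to the Re face (15S,16S as labelled; C13 of 3 is carried unchanged).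

Step 3
Reactants: 6 (3S,4S,6S)-3-(methoxymethoxy)-6,10-dimethylundeca-1,9-dien-4-ol
Product: 7 (3S,4S,6S)-4-methoxy-3-(methoxymethoxy)-6,10-dimethylundeca-1,9-diene
Conditions: NaH, MeI, THF/DMF, 0 °C → rt
Reagents that add atoms: iodomethane, CI
Why: Williamson O-methylation of the only free hydroxyl installs the C15 methyl ether; no stereocentre is touched.

Step 4
Reactants: 7 (3S,4S,6S)-4-methoxy-3-(methoxymethoxy)-6,10-dimethylundeca-1,9-diene
Product: 9 (4S,6S,7S)-6-methoxy-7-(methoxymethoxy)-4-methylnon-8-enoic acid, via aldehyde 8 (not isolated)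
Conditions: O3 (1.0 equiv, Sudan Red 7B end point), pyridine, CH2Cl2/MeOH, −78 °C; Me2S; then NaClO2, NaH2PO4, 2-methyl-2-butene, tBuOH/H2O, rt
Reagents that add atoms: ozone, [O-][O+]=O; sodium chlorite, [Na+].[O-]Cl=O
Why: Chemoselective ozonolysis of the electron-rich trisubstituted alkene (the monosubstituted vinyl group, deactivated by two neighbouring C–O bonds, reacts far more slowly) followed by Pinnick oxidation; no stereocentre is touched.

Step 5
Reactants: 9 (4S,6S,7S)-6-methoxy-7-(methoxymethoxy)-4-methylnon-8-enoic acid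
Product: 11 (4S,6S,7S)-6-methoxy-7-(methoxymethoxy)-4-methylnon-8-enamide, via mixed anhydride 10 (not isolated)
Conditions: iBuOCOCl, N-methylmorpholine, THF, −15 °C; then aq. NH3, −15 °C → rt
Reagents that add atoms: ammonia, N
Why: Mixed carbonic anhydride activation and ammonolysis give the primary amide needed for the oxazole.

Step 6
Reactants: 11 (4S,6S,7S)-6-methoxy-7-(methoxymethoxy)-4-methylnon-8-enamide; 12 1-bromobutane-2,3-dione
Product: 14 1-{2-[(3S,5S,6S)-5-methoxy-6-(methoxymethoxy)-3-methyloct-7-en-1-yl]-1,3-oxazol-4-yl}ethan-1-one, via hydroxyoxazoline 13 (not isolated)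
Conditions: 12, NaHCO3, THF, 60 °C; then (CF3CO)2O, 2,6-lutidine, 0 °C → rt
Reagents that add atoms: none
Why: Hantzsch (Blümlein–Lewy) oxazole synthesis: O-alkylation of the amide by the bromoketone, N-cyclisation onto the adjacent carbonyl to give 13 and dehydration give the 2,4-disubstituted oxazole with the distal acetyl group at C4.

Step 7
Reactants: 14 1-{2-[(3S,5S,6S)-5-methoxy-6-(methoxymethoxy)-3-methyloct-7-en-1-yl]-1,3-oxazol-4-yl}ethan-1-one
Product: 15 (2R,3S,5S)-7-(4-acetyl-1,3-oxazol-2-yl)-3-methoxy-2-(methoxymethoxy)-5-methylheptanal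
Conditions: OsO4 (2 mol %), NaIO4, 2,6-lutidine, dioxane/H2O, rt
Reagents that add atoms: osmium tetroxide (catalytic oxygen carrier), O=[Os](=O)(=O)=O; sodium periodate, [Na+].[O-]I(=O)(=O)=O
Why: Lemieux–Johnson cleavage of the only remaining alkene gives the C17 aldehyde; lutidine buffering keeps the α-alkoxy centre (C16) from epimerising.

Step 8
Reactants: 16 pent-1-en-4-yne
Product: 18 (1E)-1-iodo-2-methylpenta-1,4-diene, via vinylalane 17 (not isolated)
Conditions: AlMe3, Cp2ZrCl2 (20 mol %), CH2Cl2, 0 °C → rt; then I2, THF, −30 °C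
Reagents that add atoms: trimethylaluminium, C[Al](C)C; iodine, II
Why: Negishi zirconium-catalysed carboalumination adds Me–Al syn across the alkyne with Al at the terminus, and iodinolysis with retention gives the (E)-iodide; the isolated terminal alkene is not carbometalated.

Step 9
Reactants: 19 (R)-lactic acid
Product: 20 (2R,5R)-2-tert-butyl-5-methyl-1,3-dioxolan-4-one
Conditions: tBuCHO, TsOH (cat.), H2SO4 (cat.), pentane, reflux (Dean–Stark); recrystallise at −78 °C
Reagents that add atoms: pivalaldehyde, CC(C)(C)C=O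
Why: Seebach acetalisation gives the cis acetal (purified by crystallisation), whose acetal carbon stores the chirality of lactic acid.

Step 10
Reactants: 20 (2R,5R)-2-tert-butyl-5-methyl-1,3-dioxolan-4-one; 21 allyl bromide
Product: 22 (2R,5S)-2-tert-butyl-5-methyl-5-(prop-2-en-1-yl)-1,3-dioxolan-4-one
Conditions: LDA, THF, −78 °C; then 21, −78 → −30 °C
Reagents that add atoms: none
Why: Seebach self-regeneration of stereocentres: the enolate is alkylated anti to the tert-butyl group, which sets the quaternary centre that becomes (24S).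

Step 11
Reactants: 22 (2R,5S)-2-tert-butyl-5-methyl-5-(prop-2-en-1-yl)-1,3-dioxolan-4-one
Product: 23 2-(trimethylsilyl)ethyl (2S)-2-hydroxy-2-methylpent-4-enoate
Conditions: Me3SiCH2CH2OH, NaH (0.2 equiv), THF, 0 °C → rt
Reagents that add atoms: 2-(trimethylsilyl)ethanol, C[Si](C)(C)CCO
Why: Alkoxide transesterification opens the acylal and expels pivalaldehyde, giving a fluoride-cleavable ester without touching the quaternary centre.

Step 12
Reactants: 18 (1E)-1-iodo-2-methylpenta-1,4-diene; 23 2-(trimethylsilyl)ethyl (2S)-2-hydroxy-2-methylpent-4-enoate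
Product: 24 2-(trimethylsilyl)ethyl (2S,4Z,7E)-2-hydroxy-8-iodo-2,7-dimethylocta-4,7-dienoate
Conditions: 18 (3 equiv), Grubbs Z-selective catalyst Ru(NO3)(C–H-cyclometalated N-adamantyl-N'-(2,6-diisopropylphenyl)imidazolin-2-ylidene)(=CH-C6H4-2-OiPr) (5 mol %), THF, 35 °C, static vacuum
Reagents that add atoms: none
Why: Z-selective olefin cross-metathesis of the two terminal alkenes (syn-metallacycle on the cyclometalated Ru catalyst gives the cis C21=C22 bond; the trisubstituted iodoalkene does not take part; excess volatile 18 suppresses homodimer of 23).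

Step 13
Reactants: 15 (2R,3S,5S)-7-(4-acetyl-1,3-oxazol-2-yl)-3-methoxy-2-(methoxymethoxy)-5-methylheptanal; 24 2-(trimethylsilyl)ethyl (2S,4Z,7E)-2-hydroxy-8-iodo-2,7-dimethylocta-4,7-dienoate
Product: 25 2-(trimethylsilyl)ethyl (2S,4Z,7E,9S,10S,11S,13S)-15-(4-acetyl-1,3-oxazol-2-yl)-2,9-dihydroxy-11-methoxy-10-(methoxymethoxy)-2,7,13-trimethylpentadeca-4,7-dienoate
Conditions: CrCl2 (4 equiv), NiCl2 (2 mol %), DMSO/THF, rt
Reagents that add atoms: none
Why: Nozaki–Hiyama–Kishi coupling: the vinylchromium from 24 (E geometry retained) adds only to the aldehyde (ketone and ester are inert), and Felkin–Anh attack anti to the α-OMOM group gives the 16,17-anti alcohol (expected dr about 4:1, separable).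

Step 14
Reactants: 25 (the C17 allylic alcohol above); 26 diethyl [(E)-2-(cyclohexylamino)ethenyl]phosphonate
Product: 28 2-(trimethylsilyl)ethyl (2S,4Z,7E,9S,10S,11S,13S)-2,9-dihydroxy-11-methoxy-10-(methoxymethoxy)-2,7,13-trimethyl-15-{4-[(2E)-4-oxobut-2-en-2-yl]-1,3-oxazol-2-yl}pentadeca-4,7-dienoate, via unsaturated imine 27 (not isolated)
Conditions: 26, NaH, THF, 0 → 50 °C; then aq. (CO2H)2, THF, rt
Reagents that add atoms: water, O
Why: Nagata formylolefination (Horner–Wadsworth–Emmons addition of the phosphonate enamine anion to the methyl ketone, then imine hydrolysis) gives the enal with the thermodynamically favoured (E)-C6=C7 geometry.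

Step 15
Reactants: 28 (the 16-O-MOM enal above)
Product: 29 2-(trimethylsilyl)ethyl (2S,4Z,7E,9S,10S,11S,13S)-2,9,10-trihydroxy-11-methoxy-2,7,13-trimethyl-15-{4-[(2E)-4-oxobut-2-en-2-yl]-1,3-oxazol-2-yl}pentadeca-4,7-dienoate
Conditions: Me2BBr, 2,6-di-tert-butyl-4-methylpyridine, CH2Cl2, −78 °C; then aq. NaHCO3/THF
Reagents that add atoms: none
Why: Guindon cleavage of the MOM acetal (bromide opening of the boron-activated acetal at low temperature) frees O16; the methyl ether, silyl ester and enal survive and no stereocentre is touched.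

Step 16
Reactants: 29 (the 16,17-diol above)
Product: 30 2-(trimethylsilyl)ethyl (2S,4Z)-6-[(2R,3S,4R,5S)-3-bromo-4-hydroxy-5-{(1S,3S)-1-methoxy-3-methyl-5-[4-((2E)-4-oxobut-2-en-2-yl)-1,3-oxazol-2-yl]pentyl}-2-methyloxolan-2-yl]-2-hydroxy-2-methylhex-4-enoate
Conditions: NBS (1.05 equiv), MeCN, −30 → 0 °C, dark
Reagents that add atoms: N-bromosuccinimide, O=C1CCC(=O)N1Br
Why: 5-endo-trig bromoetherification: the bromonium ion forms on the most nucleophilic (trisubstituted) C18=C19 alkene and is opened at tertiary C19 by O16, so anti addition across the E-alkene fixes C18 relative to C19, and the envelope transition state that places Br trans to O17 (all-trans ring) gives 18S,19R.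

Step 17
Reactants: 30 (the bromotetrahydrofuran alcohol above); 31 acryloyl chloride
Product: 32 17-O-acryloyl ester of 30 (oxolane 2R,3S,4R,5R)
Conditions: 31, iPr2NEt, DMAP (5 mol %), CH2Cl2, −40 → 0 °C
Reagents that add atoms: none
Why: Acylation of the only reactive (secondary) hydroxyl; the tertiary C24 hydroxyl is inert under these conditions.

Step 18
Reactants: 32 17-O-acryloyl ester of 30; 33 (Z)-but-2-ene
Product: 36 (4S,5R)-syn-homoallylic alcohol from 32 (C5 aldehyde converted into CH(OH)–CH(CH3)–CH=CH2), via crotylborane 34 (not isolated), via borinate ester 35 (not isolated)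
Conditions: 33, nBuLi, KOtBu, THF, −78 → −45 °C; (+)-Ipc2BOMe [from (−)-α-pinene], −78 °C; BF3·OEt2; 32, −78 °C; then HOCH2CH2NH2, Et2O, rt
Reagents that add atoms: none
Why: Brown (Z)-crotylboration through a chair transition state: the Z-crotyl geometry gives the 4,5-syn relationship and the isopinocampheyl groups direct attack to the Re face of the enal (4S,5R); the reagent reacts only with the aldehyde.

Step 19
Reactants: 36 (the acrylate/terminal-vinyl diene above)
Product: 37 2-(trimethylsilyl)ethyl ester of the target macrolide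
Conditions: second-generation Grubbs catalyst (H2IMes)(PCy3)Cl2Ru=CHPh (10 mol %), toluene (1 mM), 80 °C
Reagents that add atoms: none
Why: Ring-closing metathesis between the terminal C3 vinyl group and the acrylate closes the 18-membered ring as the thermodynamically preferred (2E)-enoate; the trisubstituted alkenes and the internal Z-alkene flanked by two quaternary carbons are poor metathesis partners.

Step 20
Reactants: 37 2-(trimethylsilyl)ethyl ester of the target macrolide
Product: 38 CNP0163177.2 (target)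
Conditions: TBAF, THF, 0 °C → rt; then aq. NaHSO4
Reagents that add atoms: none
Why: Fluoride-induced fragmentation of the 2-(trimethylsilyl)ethyl ester frees the acid without hydrolytic conditions, so the macrolactone is untouched; the ring bromide has no anti-periplanar hydrogen for E2.

## Compound list

1 | prop-2-en-1-ol | C=CCO | starting material
2 | 3-(methoxymethoxy)prop-1-ene | C=CCOCOC | intermediate
3 | (S)-citronellal, (3S)-3,7-dimethyloct-6-enal | O=CC[C@@H](C)CCC=C(C)C | starting material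
4 | [(Z)-3-(methoxymethoxy)prop-2-en-1-yl]bis[(1S,2R,3S,5S)-isopinocampheyl]borane | COCO/C=C\CB([C@H]1C[C@H]2C[C@@H]([C@@H]1C)C2(C)C)[C@H]1C[C@H]2C[C@@H]([C@@H]1C)C2(C)C | intermediate
5 | bis(isopinocampheyl)borinate ester of 6 | B([C@H]1C[C@H]2C[C@@H]([C@@H]1C)C2(C)C)([C@H]1C[C@H]2C[C@@H]([C@@H]1C)C2(C)C)O[C@H]([C@@H](OCOC)C=C)C[C@@H](C)CCC=C(C)C | intermediate
6 | (3S,4S,6S)-3-(methoxymethoxy)-6,10-dimethylundeca-1,9-dien-4-ol | O[C@H]([C@@H](OCOC)C=C)C[C@@H](C)CCC=C(C)C | intermediate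
7 | (3S,4S,6S)-4-methoxy-3-(methoxymethoxy)-6,10-dimethylundeca-1,9-diene | CO[C@H]([C@@H](OCOC)C=C)C[C@@H](C)CCC=C(C)C | intermediate
8 | (4S,6S,7S)-6-methoxy-7-(methoxymethoxy)-4-methylnon-8-enal | CO[C@H]([C@@H](OCOC)C=C)C[C@@H](C)CCC=O | intermediate
9 | (4S,6S,7S)-6-methoxy-7-(methoxymethoxy)-4-methylnon-8-enoic acid | CO[C@H]([C@@H](OCOC)C=C)C[C@@H](C)CCC(=O)O | intermediate
10 | isobutyl carbonic anhydride of 9 | CO[C@H]([C@@H](OCOC)C=C)C[C@@H](C)CCC(=O)OC(=O)OCC(C)C | intermediate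
11 | (4S,6S,7S)-6-methoxy-7-(methoxymethoxy)-4-methylnon-8-enamide | CO[C@H]([C@@H](OCOC)C=C)C[C@@H](C)CCC(N)=O | intermediate
12 | 1-bromobutane-2,3-dione | CC(=O)C(=O)CBr | starting material
13 | 4-acetyl-4-hydroxy-4,5-dihydro-1,3-oxazole carrying the chain of 11 at C2 (both epimers at the carbinol carbon) | CO[C@H]([C@@H](OCOC)C=C)C[C@@H](C)CCC1=NC(O)(C(C)=O)CO1 | intermediate
14 | 1-{2-[(3S,5S,6S)-5-methoxy-6-(methoxymethoxy)-3-methyloct-7-en-1-yl]-1,3-oxazol-4-yl}ethan-1-one | CO[C@H]([C@@H](OCOC)C=C)C[C@@H](C)CCc1nc(C(C)=O)co1 | intermediate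
15 | (2R,3S,5S)-7-(4-acetyl-1,3-oxazol-2-yl)-3-methoxy-2-(methoxymethoxy)-5-methylheptanal | CO[C@H]([C@@H](OCOC)C=O)C[C@@H](C)CCc1nc(C(C)=O)co1 | intermediate
16 | pent-1-en-4-yne | C=CCC#C | starting material
17 | dimethyl[(1E)-2-methylpenta-1,4-dien-1-yl]alane | C[Al](C)/C=C(\C)CC=C | intermediate
18 | (1E)-1-iodo-2-methylpenta-1,4-diene | I/C=C(\C)CC=C | intermediate
19 | (R)-lactic acid | C[C@@H](O)C(=O)O | starting material
20 | (2R,5R)-2-tert-butyl-5-methyl-1,3-dioxolan-4-one (cis) | C[C@H]1O[C@@H](C(C)(C)C)OC1=O | intermediate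
21 | allyl bromide | C=CCBr | starting material
22 | (2R,5S)-2-tert-butyl-5-methyl-5-(prop-2-en-1-yl)-1,3-dioxolan-4-one | C[C@@]1(CC=C)O[C@@H](C(C)(C)C)OC1=O | intermediate
23 | 2-(trimethylsilyl)ethyl (2S)-2-hydroxy-2-methylpent-4-enoate | C=CC[C@](C)(O)C(=O)OCC[Si](C)(C)C | intermediate
24 | 2-(trimethylsilyl)ethyl (2S,4Z,7E)-2-hydroxy-8-iodo-2,7-dimethylocta-4,7-dienoate | I/C=C(\C)C/C=C\C[C@](C)(O)C(=O)OCC[Si](C)(C)C | intermediate
25 | 2-(trimethylsilyl)ethyl (2S,4Z,7E,9S,10S,11S,13S)-15-(4-acetyl-1,3-oxazol-2-yl)-2,9-dihydroxy-11-methoxy-10-(methoxymethoxy)-2,7,13-trimethylpentadeca-4,7-dienoate (15-OMe/16-O syn, 16-O/17-O anti) | CO[C@H]([C@@H](OCOC)[C@@H](O)/C=C(\C)C/C=C\C[C@](C)(O)C(=O)OCC[Si](C)(C)C)C[C@@H](C)CCc1nc(C(C)=O)co1 | intermediate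
26 | diethyl [(E)-2-(cyclohexylamino)ethenyl]phosphonate | CCOP(=O)(OCC)/C=C/NC1CCCCC1 | starting material
27 | N-cyclohexyl imine of enal 28 | CO[C@H]([C@@H](OCOC)[C@@H](O)/C=C(\C)C/C=C\C[C@](C)(O)C(=O)OCC[Si](C)(C)C)C[C@@H](C)CCc1nc(/C(C)=C/C=NC2CCCCC2)co1 | intermediate
28 | 2-(trimethylsilyl)ethyl (2S,4Z,7E,9S,10S,11S,13S)-2,9-dihydroxy-11-methoxy-10-(methoxymethoxy)-2,7,13-trimethyl-15-{4-[(2E)-4-oxobut-2-en-2-yl]-1,3-oxazol-2-yl}pentadeca-4,7-dienoate | CO[C@H]([C@@H](OCOC)[C@@H](O)/C=C(\C)C/C=C\C[C@](C)(O)C(=O)OCC[Si](C)(C)C)C[C@@H](C)CCc1nc(/C(C)=C/C=O)co1 | intermediate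
29 | 2-(trimethylsilyl)ethyl (2S,4Z,7E,9S,10S,11S,13S)-2,9,10-trihydroxy-11-methoxy-2,7,13-trimethyl-15-{4-[(2E)-4-oxobut-2-en-2-yl]-1,3-oxazol-2-yl}pentadeca-4,7-dienoate | CO[C@H]([C@@H](O)[C@@H](O)/C=C(\C)C/C=C\C[C@](C)(O)C(=O)OCC[Si](C)(C)C)C[C@@H](C)CCc1nc(/C(C)=C/C=O)co1 | intermediate
30 | 2-(trimethylsilyl)ethyl (2S,4Z)-6-[(2R,3S,4R,5S)-3-bromo-4-hydroxy-5-{(1S,3S)-1-methoxy-3-methyl-5-[4-((2E)-4-oxobut-2-en-2-yl)-1,3-oxazol-2-yl]pentyl}-2-methyloxolan-2-yl]-2-hydroxy-2-methylhex-4-enoate (ring: C16 chain trans to 17-OH, Br trans to 17-OH, 19-CH3 cis to Br) | CO[C@H]([C@H]1O[C@](C)(C/C=C\C[C@](C)(O)C(=O)OCC[Si](C)(C)C)[C@@H](Br)[C@@H]1O)C[C@@H](C)CCc1nc(/C(C)=C/C=O)co1 | intermediate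
31 | acryloyl chloride | C=CC(=O)Cl | starting material
32 | 17-O-acryloyl ester of 30 (oxolane 2R,3S,4R,5R) | CO[C@H]([C@H]1O[C@](C)(C/C=C\C[C@](C)(O)C(=O)OCC[Si](C)(C)C)[C@@H](Br)[C@@H]1OC(=O)C=C)C[C@@H](C)CCc1nc(/C(C)=C/C=O)co1 | intermediate
33 | (Z)-but-2-ene | C/C=C\C | starting material
34 | [(Z)-but-2-en-1-yl]bis[(1S,2R,3S,5S)-isopinocampheyl]borane | C/C=C\CB([C@H]1C[C@H]2C[C@@H]([C@@H]1C)C2(C)C)[C@H]1C[C@H]2C[C@@H]([C@@H]1C)C2(C)C | intermediate
35 | bis(isopinocampheyl)borinate ester of 36 (boron on O5) | CO[C@H]([C@H]1O[C@](C)(C/C=C\C[C@](C)(O)C(=O)OCC[Si](C)(C)C)[C@@H](Br)[C@@H]1OC(=O)C=C)C[C@@H](C)CCc1nc(/C(C)=C/[C@H](OB([C@H]2C[C@H]3C[C@@H]([C@@H]2C)C3(C)C)[C@H]2C[C@H]3C[C@@H]([C@@H]2C)C3(C)C)[C@@H](C)C=C)co1 | intermediate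
36 | 17-O-acryloyl (4S,5R)-5-hydroxy-4-methyl-3-vinyl seco compound (crotylation product of 32; 4-CH3/5-OH syn) | CO[C@H]([C@H]1O[C@](C)(C/C=C\C[C@](C)(O)C(=O)OCC[Si](C)(C)C)[C@@H](Br)[C@@H]1OC(=O)C=C)C[C@@H](C)CCc1nc(/C(C)=C/[C@H](O)[C@@H](C)C=C)co1 | intermediate
37 | 2-(trimethylsilyl)ethyl ester of the target macrolide | CO[C@H]1C[C@@H](C)CCc2nc(co2)/C(C)=C/[C@H](O)[C@@H](C)/C=C/C(=O)O[C@@H]2[C@@H]1O[C@](C)(C/C=C\C[C@](C)(O)C(=O)OCC[Si](C)(C)C)[C@H]2Br | intermediate
38 | CNP0163177.2, (2E,4S,5R,6E,13S,15S,16R,17R,18S,19R,21Z,24S)-macrolide acid | CO[C@H]1C[C@@H](C)CCc2nc(co2)/C(C)=C/[C@H](O)[C@@H](C)/C=C/C(=O)O[C@@H]2[C@@H]1O[C@](C)(C/C=C\C[C@](C)(O)C(=O)O)[C@H]2Br | target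

## Step count and risks

Total step count: 20. Longest linear sequence: 15 steps (steps 1–7, then 13–20).

The three steps most likely to fail:

Step 12 (Z-selective cross-metathesis) may give poor Z/E ratios or mainly homodimers. The fallback builds the C21=C22 bond from an alkyne instead; it sets out from 20 and comes back at 24. The lithium enolate of 20 is alkylated with propargyl bromide to (2R,5S)-2-tert-butyl-5-methyl-5-(prop-2-yn-1-yl)-1,3-dioxolan-4-one F1, which Me3SiCH2CH2OH/NaH opens to 2-(trimethylsilyl)ethyl (2S)-2-hydroxy-2-methylpent-4-ynoate F2. Separately, propargyl alcohol is carboaluminated and iodinated (AlMe3, Cp2ZrCl2; I2) to (2E)-3-iodo-2-methylprop-2-en-1-ol F3 and converted (CBr4, PPh3) into (1E)-3-bromo-1-iodo-2-methylprop-1-ene F4. Copper-mediated coupling of F2 with F4 (CuI, K2CO3, NaI, DMF) gives the skipped enyne 2-(trimethylsilyl)ethyl (2S,7E)-2-hydroxy-8-iodo-2,7-dimethyloct-7-en-4-ynoate F5, and cis semi-reduction of the alkyne (dicyclohexylborane, then AcOH) gives 24.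

Step 16 (bromoetherification of the free diol) may show poor facial selectivity next to the free allylic 17-hydroxyl, or attack other alkenes. The fallback cyclises a 17-O-silyl ether instead; it sets out from 28 and comes back at 30. Silylation of the 17-hydroxyl (TBSCl, imidazole, DMF; the tertiary hydroxyl is left) gives the 17-O-TBS ether of 28 F6. Me2BBr then removes the MOM group to give the 16-hydroxy 17-O-TBS compound F7. Cyclisation with 2,4,4,6-tetrabromocyclohexa-2,5-dienone, where the bulky non-participating silyloxy group forces bromine to the opposite face, gives the 17-O-TBS bromotetrahydrofuran F8. HF·pyridine then gives 30.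

Step 19 (ring-closing metathesis) may be diverted by the C21=C22 alkene or give oligomers. The fallback closes the ring by lactonisation instead; it sets out from 30 and comes back at 37. Compound 30 is crotylborated directly (reagent 34, as in step 18) to the 5,17-diol F9. Cross-metathesis of the terminal vinyl group of F9 with acrylic acid (second-generation Hoveyda–Grubbs catalyst (H2IMes)Cl2Ru=CH(C6H4-2-OiPr), 0.1 M, so that the unhindered terminal alkene is consumed before the hindered internal one) gives the (2E)-seco acid F10. Shiina macrolactonisation (2-methyl-6-nitrobenzoic anhydride, DMAP, toluene, high dilution) then closes the ring onto O17 to give 37; the (E)-enoate cannot lactonise onto O5 and the tertiary 24-hydroxyl is inert.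

## Further compounds

F1 | step 12 | (2R,5S)-2-tert-butyl-5-methyl-5-(prop-2-yn-1-yl)-1,3-dioxolan-4-one | C[C@@]1(CC#C)O[C@@H](C(C)(C)C)OC1=O
F2 | step 12 | 2-(trimethylsilyl)ethyl (2S)-2-hydroxy-2-methylpent-4-ynoate | C#CC[C@](C)(O)C(=O)OCC[Si](C)(C)C
F3 | step 12 | (2E)-3-iodo-2-methylprop-2-en-1-ol | OC/C(C)=C/I
F4 | step 12 | (1E)-3-bromo-1-iodo-2-methylprop-1-ene | BrC/C(C)=C/I
F5 | step 12 | 2-(trimethylsilyl)ethyl (2S,7E)-2-hydroxy-8-iodo-2,7-dimethyloct-7-en-4-ynoate | I/C=C(\C)CC#CC[C@](C)(O)C(=O)OCC[Si](C)(C)C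
F6 | step 16 | 17-O-tert-butyldimethylsilyl ether of 28 | CO[C@H]([C@@H](OCOC)[C@@H](O[Si](C)(C)C(C)(C)C)/C=C(\C)C/C=C\C[C@](C)(O)C(=O)OCC[Si](C)(C)C)C[C@@H](C)CCc1nc(/C(C)=C/C=O)co1
F7 | step 16 | 16-hydroxy 17-O-tert-butyldimethylsilyl compound (F6 without MOM) | CO[C@H]([C@@H](O)[C@@H](O[Si](C)(C)C(C)(C)C)/C=C(\C)C/C=C\C[C@](C)(O)C(=O)OCC[Si](C)(C)C)C[C@@H](C)CCc1nc(/C(C)=C/C=O)co1
F8 | step 16 | 17-O-tert-butyldimethylsilyl ether of 30 | CO[C@H]([C@H]1O[C@](C)(C/C=C\C[C@](C)(O)C(=O)OCC[Si](C)(C)C)[C@@H](Br)[C@@H]1O[Si](C)(C)C(C)(C)C)C[C@@H](C)CCc1nc(/C(C)=C/C=O)co1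
F9 | step 19 | (4S,5R)-5,17-diol from crotylboration of 30 | CO[C@H]([C@H]1O[C@](C)(C/C=C\C[C@](C)(O)C(=O)OCC[Si](C)(C)C)[C@@H](Br)[C@@H]1O)C[C@@H](C)CCc1nc(/C(C)=C/[C@H](O)[C@@H](C)C=C)co1
F10 | step 19 | (2E)-seco acid (C1 carboxylic acid, free 5-OH and 17-OH) | CO[C@H]([C@H]1O[C@](C)(C/C=C\C[C@](C)(O)C(=O)OCC[Si](C)(C)C)[C@@H](Br)[C@@H]1O)C[C@@H](C)CCc1nc(/C(C)=C/[C@H](O)[C@@H](C)/C=C/C(=O)O)co1
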